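**Retrosynthetic overview**
1. The dihydrofuran ring is the only ring to be made and is closed last, at O1–C2. Fluoride unmasks a syringyl para-quinone methide from a silylated cyclic benzylic carbonate, and the ring A phenoxide adds to it (intramolecular oxa-Michael addition, 1,6-mode). C3 dictates the trans configuration at C2.
2. The carbonate comes from a syn-1,3-diol. Its side chain is attached by Suzuki coupling of the aryl bromide with an (E)-alkenylboronate (fragment D, from propargyl alcohol).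
3. The diol comes from an Evans syn-aldol reaction, which sets C3, between a ring A arylacetyl imide and O-TBS syringaldehyde (fragment C), followed by LiBH4.
4. The imide comes from Pd-catalysed α-arylation of the zinc enolate of a bromoacetyl oxazolidinone (fragment B) with the TBS ether of 4-bromo-2-iodo-6-methoxyphenol (fragment A, from 4-bromoguaiacol).

Assumption: the SMILES is read as (2S,3R), that is trans-2,3 with an E side chain. TBS = tert-butyldimethylsilyl. NIS, TBSCl, pinacolborane and CDI count as reagents and carry no number.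

**Step 1**
Reactants: 1 4-bromo-2-methoxyphenol
Product: 2 4-bromo-2-iodo-6-methoxyphenol
Conditions: NIS (1.05 equiv), TsOH·H2O (10 mol %), MeCN, 0 °C to rt
Reagents that add atoms: N-iodosuccinimide, O=C1CCC(=O)N1I
Why: In this electrophilic aromatic iodination the free OH is the strongest director and its para position is blocked by Br, so iodine enters the only free ortho position.

**Step 2**
Reactants: 2 4-bromo-2-iodo-6-methoxyphenol
Product: 3 (4-bromo-2-iodo-6-methoxyphenoxy)(tert-butyl)dimethylsilane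
Conditions: TBSCl, imidazole, DMF, rt to 40 °C
Reagents that add atoms: tert-butyldimethylsilyl chloride, CC(C)(C)[Si](C)(C)Cl
Why: Imidazole-promoted O-silylation masks the future ring oxygen O1 with a fluoride-labile group that tolerates organozinc, boron enolate and hydride chemistry.

**Step 3**
Reactants: 4 (S)-4-benzyloxazolidin-2-one; 5 bromoacetyl bromide
Product: 7 (S)-4-benzyl-3-(2-bromoacetyl)oxazolidin-2-one, via N-lithio oxazolidinone 6 (not isolated)
Conditions: n-BuLi, THF, −78 °C; then 5, −78 to 0 °C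
Reagents that add atoms: none
Why: N-acylation of the lithiated Evans auxiliary takes place at the acyl bromide much faster than at the alkyl bromide, and the auxiliary stereocentre is not touched.

**Step 4**
Reactants: 3 (4-bromo-2-iodo-6-methoxyphenoxy)(tert-butyl)dimethylsilane; 7 (S)-4-benzyl-3-(2-bromoacetyl)oxazolidin-2-one
Product: 9 (S)-4-benzyl-3-{2-[5-bromo-2-(TBSO)-3-methoxyphenyl]acetyl}oxazolidin-2-one, via bromozinc enolate 8 (not isolated)
Conditions: 7 (1.15 equiv), Zn dust (TMSCl-activated), THF, 30 °C; then 3, Pd(dba)2 (3 mol %), P(t-Bu)3 (3 mol %), THF, rt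
Reagents that add atoms: none
Why: Reformatsky zinc insertion gives a soft, weakly basic enolate that undergoes Negishi-type palladium-catalysed α-arylation, and zerovalent palladium adds to C–I far faster than to C–Br, so the bromide is kept.

**Step 5**
Reactants: 10 syringaldehyde (4-hydroxy-3,5-dimethoxybenzaldehyde)
Product: 11 4-(TBSO)-3,5-dimethoxybenzaldehyde
Conditions: TBSCl, imidazole, DMF, rt
Reagents that add atoms: tert-butyldimethylsilyl chloride, CC(C)(C)[Si](C)(C)Cl
Why: O-silylation removes the acidic phenol before the aldol reaction and installs the fluoride trigger for the later quinone methide.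

**Step 6**
Reactants: 9 (S)-4-benzyl-3-{2-[5-bromo-2-(TBSO)-3-methoxyphenyl]acetyl}oxazolidin-2-one; 11 4-(TBSO)-3,5-dimethoxybenzaldehyde
Product: 14 (S)-4-benzyl-3-{(2S,3S)-2-[5-bromo-2-(TBSO)-3-methoxyphenyl]-3-[4-(TBSO)-3,5-dimethoxyphenyl]-3-hydroxypropanoyl}oxazolidin-2-one, via Z-dibutylboron enolate 12 (not isolated), via dibutylboron aldolate 13 (not isolated)
Conditions: Bu2BOTf, Et3N, CH2Cl2, −78 to 0 °C; 11, −78 to 0 °C; then pH 7 buffer, MeOH, 30 % H2O2, 0 °C
Reagents that add atoms: none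
Why: In this Evans syn-aldol reaction the Z-boron enolate reacts through a Zimmerman–Traxler chair on the face away from the benzyl group of the (S)-auxiliary, which sets the α-carbon (future C3) as 2S together with a 3S carbinol that is erased later.

**Step 7**
Reactants: 14 Evans aldol adduct
Product: 15 (1S,2R)-2-[5-bromo-2-(TBSO)-3-methoxyphenyl]-1-[4-(TBSO)-3,5-dimethoxyphenyl]propane-1,3-diol
Conditions: LiBH4, H2O (1 equiv), Et2O/THF, 0 °C
Reagents that add atoms: none
Why: Reductive cleavage of the imide at the exocyclic carbonyl releases auxiliary 4 and gives the 1,3-diol without epimerisation, and the descriptor of the aryl-bearing carbon changes to R only because the substituent ranks change.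

**Step 8**
Reactants: 16 propargyl alcohol
Product: 17 tert-butyldimethyl(prop-2-yn-1-yloxy)silane
Conditions: TBSCl, imidazole, CH2Cl2, 0 °C to rt
Reagents that add atoms: tert-butyldimethylsilyl chloride, CC(C)(C)[Si](C)(C)Cl
Why: Standard O-silylation removes the acidic OH before hydroboration and gives a group that falls off in the final fluoride step.

**Step 9**
Reactants: 17 tert-butyldimethyl(prop-2-yn-1-yloxy)silane
Product: 18 (E)-tert-butyldimethyl{[3-(4,4,5,5-tetramethyl-1,3,2-dioxaborolan-2-yl)prop-2-en-1-yl]oxy}silane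
Conditions: pinacolborane (1.1 equiv), Cp2Zr(H)Cl (10 mol %), Et3N (10 mol %), neat, 60 °C
Reagents that add atoms: pinacolborane, CC1(C)OBOC1(C)C
Why: Zirconocene-catalysed anti-Markovnikov syn-hydroboration of the terminal alkyne delivers only the E-alkenylboronate.

**Step 10**
Reactants: 15 bromo diol; 18 (E)-alkenylboronate
Product: 19 (1S,2R)-2-{2-(TBSO)-5-[(E)-3-(TBSO)prop-1-en-1-yl]-3-methoxyphenyl}-1-[4-(TBSO)-3,5-dimethoxyphenyl]propane-1,3-diol
Conditions: Pd(OAc)2 (3 mol %), 2-dicyclohexylphosphino-2',6'-dimethoxybiphenyl (SPhos, 6 mol %), K3PO4, THF/H2O 10:1, 45 °C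
Reagents that add atoms: none
Why: Suzuki–Miyaura coupling proceeds with retention of the E geometry, the electron-rich biaryl phosphine activates the electron-rich aryl bromide, and the free diol and the doubly ortho-flanked aryl silyl ethers tolerate the mild phosphate base.

**Step 11**
Reactants: 19 side-chain diol
Product: 21 (4S,5R)-5-{2-(TBSO)-5-[(E)-3-(TBSO)prop-1-en-1-yl]-3-methoxyphenyl}-4-[4-(TBSO)-3,5-dimethoxyphenyl]-1,3-dioxan-2-one (4,5-cis), via primary imidazole-1-carboxylate 20 (not isolated)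
Conditions: CDI (1.5 equiv), DMAP (20 mol %), CH2Cl2, rt to 40 °C
Reagents that add atoms: 1,1'-carbonyldiimidazole, O=C(n1ccnc1)n1ccnc1
Why: In this carbonylative diol protection the primary OH is acylated first and the benzylic OH then displaces imidazole, which gives a six-membered carbonate that makes the benzylic C–O bond a leaving group without breaking any bond at a stereocentre.

**Step 12**
Reactants: 21 cyclic carbonate
Product: 24 (2S,3R)-2-(4-hydroxy-3,5-dimethoxyphenyl)-3-(hydroxymethyl)-5-[(E)-3-hydroxyprop-1-en-1-yl]-7-methoxy-2,3-dihydrobenzofuran, via desilylated phenolic carbonate 22 (not isolated), via para-quinone methide 23 (not isolated)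
Conditions: TBAF (3.5 equiv), THF, 0 °C to rt; AcOH quench
Reagents that add atoms: none
Why: Fluoride removes the three silyl groups and the syringyl phenoxide expels the benzylic carbonate (1,6-elimination with loss of CO2) to give 23, which the ring A phenoxide closes by a 5-exo-trig intramolecular oxa-Michael (1,6-conjugate) addition in which C3 (R) places the aryl group trans to CH2OH (A1,3 strain minimised, and trans is also the thermodynamic isomer), so C2 becomes S.

**Compound list**
1 | 4-bromo-2-methoxyphenol | COc1cc(Br)ccc1O | starting material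
2 | 4-bromo-2-iodo-6-methoxyphenol | COc1cc(Br)cc(I)c1O | intermediate
3 | (4-bromo-2-iodo-6-methoxyphenoxy)(tert-butyl)dimethylsilane | COc1cc(Br)cc(I)c1O[Si](C)(C)C(C)(C)C | intermediate
4 | (S)-4-benzyloxazolidin-2-one | O=C1N[C@@H](Cc2ccccc2)CO1 | starting material
5 | bromoacetyl bromide | O=C(Br)CBr | starting material
6 | N-lithio (S)-4-benzyloxazolidin-2-one | [Li]N1[C@@H](Cc2ccccc2)COC1=O | intermediate
7 | (S)-4-benzyl-3-(2-bromoacetyl)oxazolidin-2-one | O=C(CBr)N1[C@@H](Cc2ccccc2)COC1=O | intermediate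
8 | bromozinc enolate (Reformatsky reagent) of 7 | Br[Zn]CC(=O)N1[C@@H](Cc2ccccc2)COC1=O | intermediate
9 | (S)-4-benzyl-3-{2-[5-bromo-2-(TBSO)-3-methoxyphenyl]acetyl}oxazolidin-2-one | O=C(Cc1cc(Br)cc(OC)c1O[Si](C)(C)C(C)(C)C)N1[C@@H](Cc2ccccc2)COC1=O | intermediate
10 | syringaldehyde | COc1cc(C=O)cc(OC)c1O | starting material
11 | 4-(TBSO)-3,5-dimethoxybenzaldehyde | COc1cc(C=O)cc(OC)c1O[Si](C)(C)C(C)(C)C | intermediate
12 | Z-dibutylboron enolate of 9 | CCCCB(CCCC)O/C(=C\c1cc(Br)cc(OC)c1O[Si](C)(C)C(C)(C)C)N1[C@@H](Cc2ccccc2)COC1=O | intermediate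
13 | dibutylboron aldolate of 14 | O=C([C@@H](c1cc(Br)cc(OC)c1O[Si](C)(C)C(C)(C)C)[C@H](OB(CCCC)CCCC)c1cc(OC)c(O[Si](C)(C)C(C)(C)C)c(OC)c1)N1[C@@H](Cc2ccccc2)COC1=O | intermediate
14 | (2S,3S)-syn-aldol imide on the (S)-auxiliary | O=C([C@@H](c1cc(Br)cc(OC)c1O[Si](C)(C)C(C)(C)C)[C@H](O)c1cc(OC)c(O[Si](C)(C)C(C)(C)C)c(OC)c1)N1[C@@H](Cc2ccccc2)COC1=O | intermediate
15 | (1S,2R)-bromo diol | OC[C@@H](c1cc(Br)cc(OC)c1O[Si](C)(C)C(C)(C)C)[C@H](O)c1cc(OC)c(O[Si](C)(C)C(C)(C)C)c(OC)c1 | intermediate
16 | propargyl alcohol | C#CCO | starting material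
17 | tert-butyldimethyl(prop-2-yn-1-yloxy)silane | C#CCO[Si](C)(C)C(C)(C)C | intermediate
18 | (E)-3-(TBSO)prop-1-enylboronic acid pinacol ester | CC(C)(C)[Si](C)(C)OC/C=C/B1OC(C)(C)C(C)(C)O1 | intermediate
19 | (1S,2R)-diol carrying the E side chain | OC[C@@H](c1cc(/C=C/CO[Si](C)(C)C(C)(C)C)cc(OC)c1O[Si](C)(C)C(C)(C)C)[C@H](O)c1cc(OC)c(O[Si](C)(C)C(C)(C)C)c(OC)c1 | intermediate
20 | primary imidazole-1-carboxylate of 19 | O=C(OC[C@@H](c1cc(/C=C/CO[Si](C)(C)C(C)(C)C)cc(OC)c1O[Si](C)(C)C(C)(C)C)[C@H](O)c1cc(OC)c(O[Si](C)(C)C(C)(C)C)c(OC)c1)n1ccnc1 | intermediate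
21 | (4S,5R)-4,5-cis-diaryl-1,3-dioxan-2-one, tris-TBS | O=C1OC[C@@H](c2cc(/C=C/CO[Si](C)(C)C(C)(C)C)cc(OC)c2O[Si](C)(C)C(C)(C)C)[C@@H](c2cc(OC)c(O[Si](C)(C)C(C)(C)C)c(OC)c2)O1 | intermediate
22 | desilylated (4S,5R)-carbonate with both phenols and the allylic OH free | O=C1OC[C@@H](c2cc(/C=C/CO)cc(OC)c2O)[C@@H](c2cc(OC)c(O)c(OC)c2)O1 | intermediate
23 | (R)-4-{3-hydroxy-2-[2-hydroxy-5-((E)-3-hydroxyprop-1-enyl)-3-methoxyphenyl]propylidene}-2,6-dimethoxycyclohexa-2,5-dien-1-one | COC1=CC(=C[C@@H](CO)c2cc(/C=C/CO)cc(OC)c2O)C=C(OC)C1=O | intermediate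
24 | (2S,3R)-2-(4-hydroxy-3,5-dimethoxyphenyl)-3-(hydroxymethyl)-5-[(E)-3-hydroxyprop-1-en-1-yl]-7-methoxy-2,3-dihydrobenzofuran | COc1cc([C@H]2Oc3c(OC)cc(/C=C/CO)cc3[C@@H]2CO)cc(OC)c1O | target

**Step count**
Total step count: 12.
Longest linear sequence: 8 (steps 1, 2, 4, 6, 7, 10, 11 and 12, from 1 to 24). The side branches are step 3, step 5, and steps 8 and 9.

**Three steps most likely to fail**

Step 4. Zinc enolates of N-acyl oxazolidinones have little precedent in palladium-catalysed arylation and may acylate themselves. The iodide also sits next to the bulky OTBS group, and the bromide must survive. The fallback sets out from 3 and comes back at 9. It brings in the two carbons as an ester and loads the auxiliary afterwards. Compound 3 is coupled with the commercial Reformatsky reagent BrZnCH2CO2t-Bu (Pd(dba)2, P(t-Bu)3, THF, rt) to give the tert-butyl arylacetate F1. CF3CO2H in CH2Cl2 at 0 °C cleaves it to the arylacetic acid F2. PivCl and Et3N convert this into the mixed pivalic anhydride F3, which acylates 4 (LiCl, Et3N, THF) to give 9.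

Step 10. The electron-rich aryl bromide may add slowly to zerovalent palladium, and the aqueous phosphate base may strip a phenolic silyl ether. The fallback sets out from 15 and comes back at 24. It builds the side chain at the acrylate oxidation level under an anhydrous amine base. A Mizoroki–Heck reaction with methyl acrylate (Pd(OAc)2, P(o-tol)3, Et3N, DMF, 90 °C) gives the cinnamate diol F4, and CDI with DMAP closes the cinnamate cyclic carbonate F5. TBAF takes this through the ester-bearing quinone methide F6 to the dihydrobenzofuran cinnamate F7. Excess i-Bu2AlH (CH2Cl2, −78 °C) then reduces the ester in the 1,2-sense to give 24.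

Step 12. The carbonate may be opened by the ring A phenoxide or by wet fluoride before the 1,6-elimination takes place. The quinone methide may also tautomerise at C3–H to a stilbene. The fallback sets out from 15 and comes back at 24. It closes the ring under acid before any acid-sensitive allylic oxygen is present. TBAF buffered with AcOH gives the bisphenol diol F8. Catalytic TsOH in CH2Cl2 dehydrates the syringyl carbinol to the bromo quinone methide F9 (in protonated form). The ring A phenol traps this under thermodynamic control to give the trans bromo dihydrobenzofuran F10. Suzuki coupling with 18 (Pd(OAc)2, SPhos, K3PO4) gives the allylic silyl ether F11, and TBAF then gives 24.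

**Further compounds**
F1 | step 4 | tert-butyl 2-[5-bromo-2-(TBSO)-3-methoxyphenyl]acetate | CC(C)(C)OC(=O)Cc1cc(Br)cc(OC)c1O[Si](C)(C)C(C)(C)C
F2 | step 4 | 2-[5-bromo-2-(TBSO)-3-methoxyphenyl]acetic acid | OC(=O)Cc1cc(Br)cc(OC)c1O[Si](C)(C)C(C)(C)C
F3 | step 4 | mixed pivalic anhydride of F2 | CC(C)(C)C(=O)OC(=O)Cc1cc(Br)cc(OC)c1O[Si](C)(C)C(C)(C)C
F4 | step 10 | methyl (E)-3-{4-(TBSO)-3-[(1S,2R)-1,3-dihydroxy-1-(4-TBSO-3,5-dimethoxyphenyl)propan-2-yl]-5-methoxyphenyl}acrylate | OC[C@@H](c1cc(/C=C/C(=O)OC)cc(OC)c1O[Si](C)(C)C(C)(C)C)[C@H](O)c1cc(OC)c(O[Si](C)(C)C(C)(C)C)c(OC)c1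
F5 | step 10 | (4S,5R)-cyclic carbonate of F4 | O=C1OC[C@@H](c2cc(/C=C/C(=O)OC)cc(OC)c2O[Si](C)(C)C(C)(C)C)[C@@H](c2cc(OC)c(O[Si](C)(C)C(C)(C)C)c(OC)c2)O1
F6 | step 10 | (R)-para-quinone methide carrying the methyl acrylate side chain | COC1=CC(=C[C@@H](CO)c2cc(/C=C/C(=O)OC)cc(OC)c2O)C=C(OC)C1=O
F7 | step 10 | methyl (E)-3-[(2S,3R)-2-(4-hydroxy-3,5-dimethoxyphenyl)-3-(hydroxymethyl)-7-methoxy-2,3-dihydrobenzofuran-5-yl]acrylate | COc1cc([C@H]2Oc3c(OC)cc(/C=C/C(=O)OC)cc3[C@@H]2CO)cc(OC)c1O
F8 | step 12 | (1S,2R)-2-(5-bromo-2-hydroxy-3-methoxyphenyl)-1-(4-hydroxy-3,5-dimethoxyphenyl)propane-1,3-diol | OC[C@@H](c1cc(Br)cc(OC)c1O)[C@H](O)c1cc(OC)c(O)c(OC)c1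
F9 | step 12 | (R)-bromo para-quinone methide | COC1=CC(=C[C@@H](CO)c2cc(Br)cc(OC)c2O)C=C(OC)C1=O
F10 | step 12 | 4-[(2S,3R)-5-bromo-3-(hydroxymethyl)-7-methoxy-2,3-dihydrobenzofuran-2-yl]-2,6-dimethoxyphenol | COc1cc([C@H]2Oc3c(OC)cc(Br)cc3[C@@H]2CO)cc(OC)c1O
F11 | step 12 | allylic TBS ether of 24 | COc1cc([C@H]2Oc3c(OC)cc(/C=C/CO[Si](C)(C)C(C)(C)C)cc3[C@@H]2CO)cc(OC)c1O
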